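## Structural features

The target is a depside: two benzene rings joined by one aryl ester, whose oxygen is O4 of ring A and whose carbonyl carbon sits on C1' of ring B. Ring A is a methyl orsellinate unit (C1 CO2Me, C2 OH hydrogen-bonded to that ester, C6 CH3, C3 and C5 unsubstituted). Ring B is hexasubstituted: going round from C1' it carries CH3 (C2'), Cl (C3'), OH (C4'), CH3 (C5') and OH (C6'), the last chelated to the depside carbonyl. There are no stereocentres, so no stereochemical relationship has to be set or preserved. The fragile elements are the aryl ester (an activated ester that bases, fluoride salts, alkoxides and nucleophilic amines cleave or transesterify), the methyl ester, the electron-rich resorcinol of ring B and the aryl chloride (lost on hydrogenolysis). The real difficulty is the ester itself: its carbonyl is flanked by the C2' methyl and the C6' hydroxyl, so acylating the weakly nucleophilic 4-hydroxyl of ring A with a 2,6-disubstituted benzoic acid is the hard bond, and ring B must in addition receive six substituents in one defined order. The key step exploits the fact that C1' (carbonyl-bearing) and C2' (methyl-bearing) are related as the α and β carbons of a but-2-ynoate, while C3' to C6' carry the 1,3-dioxygen pattern and the C-methyl of a 2-methylacetoacetate, so ring B can be grown on an unhindered alkynoate ester already attached to ring A. C3' is then the one carbon left open, ortho to the C4' hydroxyl and para to the C6' hydroxyl, which is where the chlorine belongs.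

## Logic of the disconnections

12 from 11. The bond concerned is O2–Si on ring A. The 2-oxygen of ring A is carried as a bulky silyl ether so that ring A offers neither an acidic proton nor a free phenol while ring B is built and chlorinated. Nothing is gained in skeleton, but every earlier step becomes chemoselective. The demand is an unmasking that is neither basic nor nucleophilic, because the aryl ester of 12 would not tolerate fluoride salts or alkoxides.

11 from 10. The bond cut is C3'–Cl. C3' is the only unsubstituted carbon of ring B and is activated by both hydroxyls, so an electrophilic chlorine source has one place to go. Removing the halogen leaves a ring B whose pattern maps onto two simple four-carbon building blocks. The forward step must stop after one substitution, avoid ipso attack at the methyl-bearing C5' and leave the silylated ring A untouched.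

10 from 4 and 7. The bonds cut are C1'–C6' and C2'–C3'. This divides ring B into the α and β carbons of an ynoate and a four-carbon dioxygenated diene. The decisive point is that the crowded ester is then never made by acylation: it exists as an unhindered ynoate ester before the ortho substituents appear. One ring and two C–C bonds fall away in a convergent union. The forward step must orient the partners correctly (methylene terminus of 7 to the β-carbon of 4) and aromatize by loss of the methoxy rather than the silyloxy group. It must also spare the aryl ester and the ring A silyl ether at the temperature a β-substituted ynoate requires.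

4 from 3. The bond cut is O2–Si on ring A. The cap removes the one proton that would destroy the acid-sensitive diene and deactivates ring A for the later chlorination. The demand is a silylation strong enough for a hydrogen-bonded phenol yet free of nucleophilic bases that would add to or cleave the aryl ynoate.

3 from 1 and 2. The bond cut is the acyl C–O4 bond. Both pieces are commercial, and the acid has no ortho substituents, so this esterification is ordinary. The demand is selectivity for the free 4-hydroxyl over the chelated 2-hydroxyl and an activation mild enough not to trigger conjugate addition to the triple bond.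

7 from 6, and 6 from 5. The bonds cut are the two O–Si bonds. The diene is the doubly enol-silylated form of a commercial β-keto ester, first at the ketone oxygen and then, after deprotonation at the terminal methyl, at the ester oxygen. The demand is O- rather than C-silylation and rigorous exclusion of moisture.

## Other disconnections considered

Alternative 1: The cut takes out both bonds of the depside carbonyl, C1'–C(=O) and C(=O)–O4. Ring B then arrives complete as the aryl iodide A2 (1-chloro-3-iodo-4,6-bis(methoxymethoxy)-2,5-dimethylbenzene), the carbonyl as carbon monoxide A3 and ring A as 1. In the forward step zerovalent palladium, formed from Pd(OAc)2 A4 and a wide-bite-angle bisphosphine, would add to the C–I bond of A2 and insert A3 to give an aroyl complex of divalent palladium. The 4-phenoxide of 1 would intercept this complex to give A1, the bis(methoxymethyl) ether of 12, and mild acid would then release 12.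
- In its favour: the plan is convergent, and the C–I bond should react ahead of C–Cl. The chlorine and the whole pattern of ring B are fixed before the rings meet, so no late chlorination has to be controlled; here it is better than the chosen plan. The chelated 2-hydroxyl of 1 can probably stay free, which is equal or better. A2 looks reachable in about three steps from 2,5-dimethylbenzene-1,3-diol A5 (chlorination, iodination, acetal protection), so roughly five steps would replace seven; on step count it is also the better plan.
- Against it: the key step makes exactly the bond that is hardest in this molecule, at a carbon flanked by a methyl and a methoxymethoxy group, with an electron-poor phenol as nucleophile. Capture of a di-ortho-substituted aroyl palladium species by such a phenoxide is expected to be slow. Hydrodehalogenation, direct C–O coupling and attack of the phenoxide on the activated ester of A1 could then compete. The first chlorination of A5 must also stop at one of two equivalent positions, and a toxic gas is needed.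
- Comparison: the chosen plan makes the ester from an unhindered acid and creates the congestion afterwards by C–C bond formation driven by aromatization. Structurally both give the same depside. Mechanistically the alternative carries more risk in its central step, and in step economy it is ahead.

Alternative 2: Ring B is cut at C2'–C3' and C4'–C5'. This isolates C3'–C4' as a ketene acetal, 1,1-dimethoxyethene A8, and the other four ring carbons as the 2-pyranone A7 (methyl 4-methoxy-2,5-dimethyl-6-oxo-6H-pyran-3-carboxylate). Forward, the electron-rich alkene would add across the diene termini of the electron-poor pyranone, its methylene carbon going to the methyl-bearing carbon next to the ring oxygen. The bridged lactone would then undergo decarboxylative cycloreversion, and loss of one alkoxy group would aromatize to A6, methyl 2,4-dimethoxy-3,6-dimethylbenzoate.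
- In its favour: the regiochemistry rests on the same polarity matching as in the chosen plan and is its equal. Both partners are thermally robust and insensitive to moisture, which is better than a trimethylsilyl ketene acetal diene. The cycloreversion makes the sequence irreversible.
- Against it: A6 is ring B alone, as a methyl ester with two methyl ethers. The way to 12 would still need chlorination at C3', saponification of a di-ortho-substituted ester and the hindered esterification with 1 that the chosen plan avoids. It would also need cleavage of two aryl methyl ethers; the non-chelated one at C4' calls for a boron trihalide strong enough to endanger both esters. A7 itself needs several steps.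
- Comparison: structurally the alternative leaves the depside bond unsolved. Mechanistically both are polar (4+2) cycloadditions that end in aromatization. In step economy it is the longer plan, about nine or ten steps against seven, with a weaker endgame.

Alternative 3: Ring B is cut into the diazo ketone A10 (methyl (E)-5-diazo-3-methyl-4-oxopent-2-enoate), which supplies C1', C2', C3' and C6', and the siloxyalkyne A11 (triisopropyl(prop-1-yn-1-yloxy)silane), which supplies C4' and C5'. Forward, irradiation of A10 would trigger a Wolff rearrangement to a vinylketene (C2'–C3'). This would add to A11 in a (2+2) sense (C5'–C6' and C3'–C4'). Four-electron opening of the cyclobutenone and six-electron closure of the dienylketene (C1'–C6'), then tautomerization, would give A9, methyl 2-hydroxy-3,6-dimethyl-4-(triisopropylsilyloxy)benzoate.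
- In its favour: the regiochemistry follows from the connectivity of the cascade rather than from polarity matching, and is at least the equal of the chosen plan. The two ring B oxygens emerge differentiated (free chelated hydroxyl, silyl ether at C4'); this is better than the chosen plan where they must be told apart, though 12 does not require it. The conditions are neutral.
- Against it: both partners must be prepared, one a diazo compound with its handling hazard, the other an oxygen-sensitive ynol silyl ether. The photochemical step scales poorly. A9 is again only ring B as a methyl ester, so chlorination, hydrolysis of a 2,6-disubstituted salicylate, the hindered esterification with 1 and desilylation would follow.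
- Comparison: mechanistically, four consecutive pericyclic events must all run cleanly, against one cycloaddition and one elimination. Structurally the depside bond stays open. In step economy about ten steps stand against seven.

Key step: step 5

Assumption: ring B locants are primed and run from the carbonyl-bearing C1' through C2' (methyl), C3' (chlorine), C4' (hydroxyl) and C5' (methyl) to C6' (chelated hydroxyl). Compounds 6 and 7 are used as double-bond isomer mixtures and 8 is racemic; all of these elements are erased on aromatization. The mapping of the ynoate and diene carbons onto ring B was checked atom by atom and needed no change.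

## Route

Step 1
Reactants: 1 methyl 2,4-dihydroxy-6-methylbenzoate (methyl orsellinate); 2 but-2-ynoic acid
Product: 3 methyl 4-(but-2-ynoyloxy)-2-hydroxy-6-methylbenzoate
Conditions: DCC (1.1 equiv), DMAP (5 mol %), CH2Cl2, −20 → 0 °C
Reagents that add atoms: none
Why: Steglich esterification, the usual way to aryl but-2-ynoates; the free 4-hydroxyl reacts because the 2-hydroxyl is locked in a hydrogen bond to the neighbouring ester. Low DMAP loading and low temperature limit conjugate addition to the activated triple bond and isomerization to the allenoate.

Step 2
Reactants: 3 methyl 4-(but-2-ynoyloxy)-2-hydroxy-6-methylbenzoate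
Product: 4 methyl 4-(but-2-ynoyloxy)-2-(tert-butyldimethylsilyloxy)-6-methylbenzoate
Conditions: TBSOTf (1.3 equiv), 2,6-lutidine (2 equiv), CH2Cl2, −78 → 0 °C
Reagents that add atoms: tert-butyldimethylsilyl trifluoromethanesulfonate (TBSOTf), CC(C)(C)[Si](C)(C)OS(=O)(=O)C(F)(F)F
Why: Silyl triflate O-silylation is strong enough for a hydrogen-bonded phenol. The hindered, non-nucleophilic base is chosen instead of imidazole or DMAP so that the electrophilic aryl ynoate suffers neither acyl transfer nor conjugate addition.

Step 3
Reactants: 5 methyl 2-methyl-3-oxobutanoate
Product: 6 methyl 2-methyl-3-(trimethylsilyloxy)but-2-enoate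
Conditions: TMSCl (1.5 equiv), Et3N (1.6 equiv), toluene, rt, 48 h; filter, concentrate
Reagents that add atoms: chlorotrimethylsilane (TMSCl), C[Si](C)(C)Cl
Why: Enol silylation of a β-keto ester under amine-base conditions, the standard first stage of a 1,3-bis(silyloxy)diene synthesis; the ketone oxygen is silylated and the conjugated enoate results.

Step 4
Reactants: 6 methyl 2-methyl-3-(trimethylsilyloxy)but-2-enoate
Product: 7 1-methoxy-2-methyl-1,3-bis(trimethylsilyloxy)buta-1,3-diene
Conditions: LDA (1.3 equiv, commercial solution), THF, −78 °C; TMSCl (1.5 equiv), −78 °C → rt; pentane, filter under argon, use at once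
Reagents that add atoms: chlorotrimethylsilane (TMSCl), C[Si](C)(C)Cl
Why: Kinetic γ-deprotonation of the vinylogous ester at its terminal methyl gives the dienolate, which the hard silyl chloride traps on the ester oxygen (second stage of the bis(silyloxy)diene synthesis). The methyl on C2 is not acidified and stays untouched.

Step 5
Reactants: 4 methyl 4-(but-2-ynoyloxy)-2-(tert-butyldimethylsilyloxy)-6-methylbenzoate; 7 1-methoxy-2-methyl-1,3-bis(trimethylsilyloxy)buta-1,3-diene
Product: 10 methyl 2-(tert-butyldimethylsilyloxy)-4-(2,4-dihydroxy-3,6-dimethylbenzoyloxy)-6-methylbenzoate, via cyclohexa-1,4-diene cycloadduct 8 (not isolated), via bis(trimethylsilyl) aryl ether 9 (not isolated)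
Conditions: 7 (3 equiv), PhMe (1 M), sealed tube, 110 °C; then 1 M HCl, THF, 0 °C
Reagents that add atoms: none
Why: This is a normal-electron-demand (4+2) cycloaddition of the electron-rich 1,1,3-trioxygenated diene 7 with the electron-poor aryl ynoate 4; the closest known reaction type is the Diels–Alder reaction of bis(silyloxy) ketene acetal dienes with acetylenic esters that aromatizes to resorcylates. Bond formation is asynchronous: the unsubstituted methylene terminus of 7, which has the largest HOMO coefficient, attacks the β-carbon of the ynoate (C2'–C3'), and the ketene acetal carbon then bonds to the α-carbon (C1'–C6'). Ring B is thereby closed as a six-membered carbocycle in an intermolecular (4+2) mode, which in the stepwise limit is a vinylogous Mukaiyama–Michael addition followed by 6-exo-trig capture of the silyloxycarbenium ion by the allenoate carbon. The 1,4-cyclohexadiene 8 aromatizes, on heating or at the latest on acidification, by 1,4-elimination of methanol across C3'–H and C6'–OMe to give 9; acid cleaves the Si–O bond of the mixed acetal first and the hemiketal then expels methanol, so oxygen and not methoxy should remain at C6'. Dilute acid finally removes the two aryl trimethylsilyl ethers, while the bulkier tert-butyldimethylsilyl ether of ring A is expected to persist. No stereocentre is formed that survives, since the acetal carbon of 8 is flattened on aromatization. The selectivity needed is regiochemical and chemoselective: polarity matching fixes the orientation, the silyl cap on O2 of ring A removes the only proton that would quench 7, and the aryl ester makes the triple bond a better acceptor than an alkyl ester would. If some methoxy group were left at C6' by silanol loss, it would sit ortho to the carbonyl, where BCl3 demethylates under chelation control.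

Step 6
Reactants: 10 methyl 2-(tert-butyldimethylsilyloxy)-4-(2,4-dihydroxy-3,6-dimethylbenzoyloxy)-6-methylbenzoate
Product: 11 methyl 2-(tert-butyldimethylsilyloxy)-4-(3-chloro-4,6-dihydroxy-2,5-dimethylbenzoyloxy)-6-methylbenzoate
Conditions: NCS (1.05 equiv), MeCN, 0 °C → rt, dark
Reagents that add atoms: N-chlorosuccinimide (NCS), O=C1CCC(=O)N1Cl
Why: Electrophilic aromatic chlorination of a resorcinol; C3' is the only open carbon of ring B and is ortho to the C4' hydroxyl and para to the chelated C6' hydroxyl. Ring A, an acyloxy silyl ether bearing an ester, is far less nucleophilic and should not react with one equivalent.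

Step 7
Reactants: 11 methyl 2-(tert-butyldimethylsilyloxy)-4-(3-chloro-4,6-dihydroxy-2,5-dimethylbenzoyloxy)-6-methylbenzoate
Product: 12 methyl 4-(3-chloro-4,6-dihydroxy-2,5-dimethylbenzoyloxy)-2-hydroxy-6-methylbenzoate
Conditions: HF·pyridine, pyridine, THF, 0 °C → rt
Reagents that add atoms: none
Why: Fluoride-mediated cleavage of an aryl silyl ether under buffered, weakly acidic conditions. Unlike basic fluoride salts, this should leave the depside ester, the methyl ester and the aryl chloride untouched.

## Compound list

1 | methyl 2,4-dihydroxy-6-methylbenzoate (methyl orsellinate) | COC(=O)c1c(C)cc(O)cc1O | starting material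
2 | but-2-ynoic acid | CC#CC(=O)O | starting material
3 | methyl 4-(but-2-ynoyloxy)-2-hydroxy-6-methylbenzoate | COC(=O)c1c(C)cc(OC(=O)C#CC)cc1O | intermediate
4 | methyl 4-(but-2-ynoyloxy)-2-(tert-butyldimethylsilyloxy)-6-methylbenzoate | COC(=O)c1c(C)cc(OC(=O)C#CC)cc1O[Si](C)(C)C(C)(C)C | intermediate
5 | methyl 2-methyl-3-oxobutanoate (racemic, enolizable) | COC(=O)C(C)C(C)=O | starting material
6 | methyl 2-methyl-3-(trimethylsilyloxy)but-2-enoate (E/Z mixture) | COC(=O)C(C)=C(C)O[Si](C)(C)C | intermediate
7 | 1-methoxy-2-methyl-1,3-bis(trimethylsilyloxy)buta-1,3-diene (ketene acetal isomer mixture) | COC(O[Si](C)(C)C)=C(C)C(=C)O[Si](C)(C)C | intermediate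
8 | methyl 2-(tert-butyldimethylsilyloxy)-4-{[6-methoxy-2,5-dimethyl-4,6-bis(trimethylsilyloxy)cyclohexa-1,4-diene-1-carbonyl]oxy}-6-methylbenzoate (racemic) | COC(=O)c1c(C)cc(OC(=O)C2=C(C)CC(O[Si](C)(C)C)=C(C)C2(OC)O[Si](C)(C)C)cc1O[Si](C)(C)C(C)(C)C | intermediate
9 | methyl 2-(tert-butyldimethylsilyloxy)-4-{[3,6-dimethyl-2,4-bis(trimethylsilyloxy)benzoyl]oxy}-6-methylbenzoate | COC(=O)c1c(C)cc(OC(=O)c2c(C)cc(O[Si](C)(C)C)c(C)c2O[Si](C)(C)C)cc1O[Si](C)(C)C(C)(C)C | intermediate
10 | methyl 2-(tert-butyldimethylsilyloxy)-4-(2,4-dihydroxy-3,6-dimethylbenzoyloxy)-6-methylbenzoate | COC(=O)c1c(C)cc(OC(=O)c2c(C)cc(O)c(C)c2O)cc1O[Si](C)(C)C(C)(C)C | intermediate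
11 | methyl 2-(tert-butyldimethylsilyloxy)-4-(3-chloro-4,6-dihydroxy-2,5-dimethylbenzoyloxy)-6-methylbenzoate | COC(=O)c1c(C)cc(OC(=O)c2c(C)c(Cl)c(O)c(C)c2O)cc1O[Si](C)(C)C(C)(C)C | intermediate
12 | methyl 4-(3-chloro-4,6-dihydroxy-2,5-dimethylbenzoyloxy)-2-hydroxy-6-methylbenzoate | COC(=O)c1c(C)cc(OC(=O)c2c(C)c(Cl)c(O)c(C)c2O)cc1O | target

## Step count and risk

Total step count: 7. Longest linear sequence: 5 steps (1, 2, 5, 6, 7); the diene branch (steps 3 and 4) joins at step 5.

Step 5 (key step). The cycloaddition onto a β-methyl ynoate may be slow at temperatures the bis(silyloxy)diene tolerates, so that silyl migration and protodesilylation of 7 outrun the addition. The activated aryl ester could also transfer its acyl group to the diene. Aromatization could proceed by loss of silanol instead of methanol, leaving a methoxy group at C6'. The fallback sets out from 1 and returns at 10; it gives up ring construction on the ester and makes the depside bond by acylation.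
- Commercial methyl 2,4-dihydroxy-3,6-dimethylbenzoate F1 would be benzylated on both hydroxyls (BnBr, K2CO3, DMF, 60 °C) to methyl 2,4-bis(benzyloxy)-3,6-dimethylbenzoate F2.
- Forcing saponification (KOH, aqueous DMSO, 100 °C) would give 2,4-bis(benzyloxy)-3,6-dimethylbenzoic acid F3.
- Activated as its mixed anhydride with trifluoroacetic anhydride in toluene, F3 should acylate the 4-hydroxyl of 1 through the acylium ion that a 2,6-disubstituted acid forms readily. The product is methyl 4-[2,4-bis(benzyloxy)-3,6-dimethylbenzoyloxy]-2-hydroxy-6-methylbenzoate F4.
- Silylation as in step 2 would give methyl 4-[2,4-bis(benzyloxy)-3,6-dimethylbenzoyloxy]-2-(tert-butyldimethylsilyloxy)-6-methylbenzoate F5, and hydrogenolysis (H2, Pd/C, EtOAc) would return 10.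

Step 4. The dienolate may be silylated partly on carbon, the amide base may attack the ester, and the trimethylsilyl ketene acetal may be lost by hydrolysis or silyl migration during isolation. The fallback sets out from 5 and returns at 7 in one flask by soft enolization: TMSOTf (2.2 equiv) and Et3N (2.5 equiv) in Et2O at 0 °C should silylate both oxygens without a lithium amide. The ether layer would be separated from the ammonium triflate and used directly. This makes no new compound.

Step 6. The product is still an electron-rich resorcinol, so a second chlorination or dearomatizing ipso attack at the methyl-bearing C5' between the two hydroxyls may compete. The fallback sets out from 7 and returns at 11; it brings the chlorine in with the diene instead of by aromatic substitution.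
- NCS (CH2Cl2, −78 °C) would chlorinate 7 at its nucleophilic terminal carbon, and aqueous work-up would give methyl 4-chloro-2-methyl-3-oxobutanoate F6.
- The two silylations of steps 3 and 4 would lead through methyl 4-chloro-2-methyl-3-(trimethylsilyloxy)but-2-enoate F7 to 4-chloro-1-methoxy-2-methyl-1,3-bis(trimethylsilyloxy)buta-1,3-diene F8.
- Cycloaddition of F8 with 4 under the conditions of step 5 would place the chlorinated carbon at C3' and deliver 11 after acidic work-up. The chlorinated terminus is less nucleophilic, so this variant is expected to need a higher temperature.

Step 2. Silylation of the strongly hydrogen-bonded phenol may stay incomplete, and prolonged exposure to silyl triflate and base may degrade the aryl ynoate by acyl transfer or conjugate addition. The fallback sets out from 3 and returns at 12; it dispenses with an isolated protecting group.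
- 3 would be silylated in the cycloaddition flask with N,O-bis(trimethylsilyl)acetamide (toluene, 60 °C) to methyl 4-(but-2-ynoyloxy)-6-methyl-2-(trimethylsilyloxy)benzoate F9, which would react with 7 as in step 5.
- Acidic work-up would remove all three trimethylsilyl groups to give methyl 4-(2,4-dihydroxy-3,6-dimethylbenzoyloxy)-2-hydroxy-6-methylbenzoate F10.
- One equivalent of NCS should then chlorinate F10 to 12, relying only on the much higher nucleophilicity of the resorcinol ring B over the acyloxyphenol ring A. This is two steps shorter, but ring A is unprotected during the chlorination.

## Further compounds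

F1 | step 5 | methyl 2,4-dihydroxy-3,6-dimethylbenzoate | COC(=O)c1c(C)cc(O)c(C)c1O
F2 | step 5 | methyl 2,4-bis(benzyloxy)-3,6-dimethylbenzoate | COC(=O)c1c(C)cc(OCc2ccccc2)c(C)c1OCc1ccccc1
F3 | step 5 | 2,4-bis(benzyloxy)-3,6-dimethylbenzoic acid | OC(=O)c1c(C)cc(OCc2ccccc2)c(C)c1OCc1ccccc1
F4 | step 5 | methyl 4-[2,4-bis(benzyloxy)-3,6-dimethylbenzoyloxy]-2-hydroxy-6-methylbenzoate | COC(=O)c1c(C)cc(OC(=O)c2c(C)cc(OCc3ccccc3)c(C)c2OCc2ccccc2)cc1O
F5 | step 5 | methyl 4-[2,4-bis(benzyloxy)-3,6-dimethylbenzoyloxy]-2-(tert-butyldimethylsilyloxy)-6-methylbenzoate | COC(=O)c1c(C)cc(OC(=O)c2c(C)cc(OCc3ccccc3)c(C)c2OCc2ccccc2)cc1O[Si](C)(C)C(C)(C)C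
F0 | step 4 | none | none
F6 | step 6 | methyl 4-chloro-2-methyl-3-oxobutanoate (racemic) | COC(=O)C(C)C(=O)CCl
F7 | step 6 | methyl 4-chloro-2-methyl-3-(trimethylsilyloxy)but-2-enoate | COC(=O)C(C)=C(CCl)O[Si](C)(C)C
F8 | step 6 | 4-chloro-1-methoxy-2-methyl-1,3-bis(trimethylsilyloxy)buta-1,3-diene | COC(O[Si](C)(C)C)=C(C)C(=CCl)O[Si](C)(C)C
F9 | step 2 | methyl 4-(but-2-ynoyloxy)-6-methyl-2-(trimethylsilyloxy)benzoate | COC(=O)c1c(C)cc(OC(=O)C#CC)cc1O[Si](C)(C)C
F10 | step 2 | methyl 4-(2,4-dihydroxy-3,6-dimethylbenzoyloxy)-2-hydroxy-6-methylbenzoate | COC(=O)c1c(C)cc(OC(=O)c2c(C)cc(O)c(C)c2O)cc1O
A1 | alternative 1 | methyl 4-[3-chloro-4,6-bis(methoxymethoxy)-2,5-dimethylbenzoyloxy]-2-hydroxy-6-methylbenzoate | COC(=O)c1c(C)cc(OC(=O)c2c(C)c(Cl)c(OCOC)c(C)c2OCOC)cc1O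
A2 | alternative 1 | 1-chloro-3-iodo-4,6-bis(methoxymethoxy)-2,5-dimethylbenzene | Cc1c(I)c(OCOC)c(C)c(OCOC)c1Cl
A3 | alternative 1 | carbon monoxide | [C-]#[O+]
A4 | alternative 1 | palladium diacetate | CC(=O)[O-].CC(=O)[O-].[Pd+2]
A5 | alternative 1 | 2,5-dimethylbenzene-1,3-diol | Cc1cc(O)c(C)c(O)c1
A6 | alternative 2 | methyl 2,4-dimethoxy-3,6-dimethylbenzoate | COC(=O)c1c(C)cc(OC)c(C)c1OC
A7 | alternative 2 | methyl 4-methoxy-2,5-dimethyl-6-oxo-6H-pyran-3-carboxylate | COC(=O)C1=C(C)OC(=O)C(C)=C1OC
A8 | alternative 2 | 1,1-dimethoxyethene | C=C(OC)OC
A9 | alternative 3 | methyl 2-hydroxy-3,6-dimethyl-4-(triisopropylsilyloxy)benzoate | COC(=O)c1c(C)cc(O[Si](C(C)C)(C(C)C)C(C)C)c(C)c1O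
A10 | alternative 3 | methyl (E)-5-diazo-3-methyl-4-oxopent-2-enoate | COC(=O)/C=C(\C)C(=O)C=[N+]=[N-]
A11 | alternative 3 | triisopropyl(prop-1-yn-1-yloxy)silane | CC#CO[Si](C(C)C)(C(C)C)C(C)C
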